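The data are simulated for substances that don't exist; noise was put on by code.

Target is what a substrate molecule becomes when it turns the right way at a fork: it meets partner, or it goes to a side product. The loss to side product A needs a second substrate, so it weakens as substrate is used.

| flask | substrate | partner | temperature | remark | time |
|---|---|---|---|---|---|
| grey | 0.084 M | 0.45 M | 10 °C | run made earlier |  |
| ochre | 0.34 M | 0.45 M | 25 °C | run made earlier |  |
| violet | 1.4 M | 0.45 M | 10 °C | run made earlier |  |
| autumn | 1.0 M | 0.450 M | 25 °C |  | 25 h |
| spring | 0.10 M | 0.450 M | 25 °C |  | 25 h |
| dawn | 0.20 M | 0.450 M | 25 °C |  | 25 h |
| winter | 1.2 M | 0.450 M | 25 °C |  | 25 h |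
| midnight | 0.30 M | 0.450 M | 25 °C |  | 25 h |

- grey (time / h: target / %): 3.00: 4; 8.00: 9; 15.0: 18; 25.0: 22; 40.0: 28
- ochre (time / h: target / %): 1.50: 8; 4.00: 18; 8.00: 23; 12.0: 25; 20.0: 31
- violet (time / h: target / %): 3.00: 0; 5.00: 7; 10.0: 5; 20.0: 7; 40.0: 9

(standard deviation of a reading: 1.5 percentage points)

- percent here means substrate units held: one side product A or side product B counts as two
- the earlier runs were read with a standard deviation of 1.5 percentage points
- on the list of suspects stand: substrate + partner -> target; 2 substrate -> side product A; substrate + target -> side product B

* all flasks from highest to lowest amount of target, in percent of the substrate charged, at 25 h (autumn / spring / dawn / winter / midnight)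
* the amount of target, in percent of the substrate charged of the flask you put first, at 25 h
* the amount of target, in percent of the substrate charged of the flask you put last, at 25 h

Call x the fork number, a selectivity factor: the side rate over the target rate at the start of a flask. With a fraction s of the charge left and partner held at its charge, a molecule's chance of target is one over one plus x times s. Summed over a run taken to its end, with partner so held, the yield is the natural log of one plus x, divided by x. We take the last ochre reading, 31%, as a stand-in for that run's end, though the readings still rose 6 percentage points over the last 8.00 h. Solving the yield rule gives ochre a working fork number of 6.46, a reading that carries the scatter and lumps in with the loss to side product A the loss to side product B, the fall of partner and the unfinished run. The new flasks share ochre's partner and temperature, so x scales with the charge.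

Winter starts at x = 22.8. In the first instants our rule gives a molecule a chance of target of 4.20%, so by our reckoning nearly all of what reacts goes aside. In the middle, with 0.5 of the charge left, the chance is 8.06%. Towards the end the chance climbs, to 14.9% with 0.250 of the charge left. The sum for winter is 13.9%.

Spring starts at x = 1.90, with a chance of 34.5% that reaches 51.3% at the same midpoint, and sums to 56.0%. The yield falls as x rises, so our order follows the charge: spring, dawn, midnight, autumn, winter.

The forecast has spring > dawn > midnight > autumn > winter, with 50% (42% to 57%) on top, lower than ours, and 14% (8% to 18%) last, on the ground that “Yield falls sharply as substrate charge rises”. The flasks give spring > dawn > midnight > autumn > winter, with spring at 54.0% and winter at 12.2%.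

    substrate + partner → target (k = 3.96 × 10⁻⁵ /M/s, Ea = 81.0 kJ/mol)
    2 substrate → side product A (k = 6.72 × 10⁻⁵ /M/s, Ea = 80.0 kJ/mol)
    substrate + target → side product B (k = 4.30 × 10⁻⁵ /M/s, Ea = 68.0 kJ/mol)
    (constants at 25 °C)

Our 13.9% for winter stands 1.7 points above the flask, where at the start the step to side product A uses substrate 9.1 times as fast as the step to target, less than our working 22.8. Take the winter charge with 0.27 M of partner instead: the fork number rises to 38.0, our rule gives 9.64%, and that flask holds 7.57%.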